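**Plan**

- Retrosynthesis: both lactones are opened at O2–C3 and O2'–C3' (enol-lactonisation of γ-keto acids). The bicyclo[2.2.2]octene is cut at C7'–C7a' and C4'–C3a' (Diels–Alder of a ring-A-fused diene C4'=C5'–C6'(SPh)=C7' with an acetylenic keto ester). C1 is taken off C7a (carbonylation of an enol triflate). Ring A is cut at C7a–C3a and C4–C5.
- Enabling feature: ring A (C7a, C3a, C4, C5, C6, C7) is a cyclohexene cis-fused at C6–C7. Lifting out C3a and C4 leaves the four-membered ketone C7a–C7–C6–C5 on a cyclohexene, which is the [2+2] adduct of ketene and 1,3-cyclohexadiene with C6 and C7 already set.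
- Forward order: cyclobutanone (steps 1–5), ring A by nickel-catalysed alkyne insertion (step 8), C1 (step 11), diene from the C6'=C7' alkene (steps 12–16), bicyclo[2.2.2]octadiene (step 19), lactones A and B together in the last step.
- Stereochemistry: C6 and C7 come from the cis [2+2] adduct, resolved with a lipase, and are not touched again. C4' and C7' arise in the Diels–Alder step by addition anti to ring A. C6' is set by hydride attack on the open face followed by Mitsunobu inversion. Both Z alkenes are the thermodynamic result of enol-lactonisation.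

Key step: step 8

Remark: locants follow the phthalide numbering of the target (primes on the hydroxylated half), also in intermediates.
Remark: racemic compounds 4–7 are drawn as the enantiomer that is carried on.
Assumption: the lipase in step 4 cleaves the (7R)-acetate faster, in line with the large/medium substituent model for esters of secondary carbinols.

**Step 1**
Reactants: 1 1,3-cyclohexadiene; 2 trichloroacetyl chloride
Product: 4 rac-(1R,6S)-8,8-dichlorobicyclo[4.2.0]oct-2-en-7-one, via dichloroketene 3 (not isolated)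
Conditions: Zn (activated), Et2O, ultrasound, 20 °C
Reagents that add atoms: none
Why: Zinc strips two chlorines from 2 to give dichloroketene, whose thermal ketene–alkene [2+2] cycloaddition to one double bond of the diene is suprafacial on the alkene and places the carbonyl carbon on the diene terminus, so the cis ring fusion (C6 and C7) is set, as the racemate.

**Step 2**
Reactants: 4 rac-(1R,6S)-8,8-dichlorobicyclo[4.2.0]oct-2-en-7-one
Product: 5 rac-(1R,6S)-bicyclo[4.2.0]oct-2-en-7-one
Conditions: Zn, AcOH, 70 °C
Reagents that add atoms: none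
Why: Zinc in acetic acid removes both α-chlorines by reductive dehalogenation of the α-halo ketone without touching the ring-fusion centres or the alkene.

**Step 3**
Reactants: 5 rac-(1R,6S)-bicyclo[4.2.0]oct-2-en-7-one
Product: 7 rac-(1R,6S,7R)-bicyclo[4.2.0]oct-2-en-7-yl acetate (endo), via lithium alkoxide 6 (not isolated)
Conditions: LiBH(s-Bu)3, THF, −78 °C; then Ac2O, −78 → 20 °C
Reagents that add atoms: acetic anhydride, CC(=O)OC(C)=O
Why: The hindered borohydride attacks the cyclobutanone from the convex face, away from the six-membered ring, so the alkoxide is endo (cis to the ring carbons), and it is acetylated in the same flask (diastereoselective hydride reduction with O-acylation).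

**Step 4**
Reactants: 7 rac-(1R,6S,7R)-bicyclo[4.2.0]oct-2-en-7-yl acetate
Product: 8 (1R,6S,7R)-bicyclo[4.2.0]oct-2-en-7-ol
Conditions: Burkholderia cepacia lipase (Amano PS), phosphate buffer pH 7/acetone, 30 °C, stopped just short of half conversion
Reagents that add atoms: none
Why: Lipase-catalysed enantioselective ester hydrolysis (enzymatic kinetic resolution): the (7R)-acetate, whose larger carbinol substituent is the ring-fusion carbon, is cleaved fast, while the (1S,6R,7S)-acetate stays behind and is separated by chromatography.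

**Step 5**
Reactants: 8 (1R,6S,7R)-bicyclo[4.2.0]oct-2-en-7-ol
Product: 9 (1R,6S)-bicyclo[4.2.0]oct-2-en-7-one
Conditions: (n-Pr4N)RuO4 (cat.), NMO, 4 Å MS, CH2Cl2, 20 °C
Reagents that add atoms: none
Why: Perruthenate-catalysed oxidation of the secondary alcohol under neutral conditions returns the ketone; the α ring-fusion centre cannot epimerise because a trans-fused four/six system is prohibitively strained.

**Step 6**
Reactants: 10 pentanoyl chloride; 11 trimethylsilylacetylene
Product: 12 1-(trimethylsilyl)hept-1-yn-3-one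
Conditions: PdCl2(PPh3)2 (cat.), CuI (cat.), Et3N, THF, 20 °C
Reagents that add atoms: none
Why: Acyl Sonogashira coupling: the copper acetylide transmetallates to the acylpalladium complex from oxidative addition of the acid chloride and reductive elimination gives the ynone.

**Step 7**
Reactants: 12 1-(trimethylsilyl)hept-1-yn-3-one
Product: 13 2-butyl-2-[(trimethylsilyl)ethynyl]-1,3-dioxolane
Conditions: Me3SiOCH2CH2OSiMe3, Me3SiOTf (cat.), CH2Cl2, −78 → −20 °C
Reagents that add atoms: 1,2-bis(trimethylsilyloxy)ethane, C[Si](C)(C)OCCO[Si](C)(C)C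
Why: Silyl-triflate-catalysed ketalisation with the bis-silyl ether of ethylene glycol at low temperature, the method of choice for conjugated ynones that resist azeotropic ketalisation, masks the C3 ketone as a dioxolane that the nickel step tolerates.

**Step 8**
Reactants: 9 (1R,6S)-bicyclo[4.2.0]oct-2-en-7-one; 13 2-butyl-2-[(trimethylsilyl)ethynyl]-1,3-dioxolane
Product: 14 (4aR,8aS)-2-(2-butyl-1,3-dioxolan-2-yl)-3-(trimethylsilyl)-4a,7,8,8a-tetrahydronaphthalen-1(4H)-one (ring A enone: C7a ketone; ketal on C3a; silyl on C4)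
Conditions: Ni(cod)2 (10 mol %), PCy3 (20 mol %), toluene, 100 °C
Reagents that add atoms: none
Why: Zerovalent nickel joins the strained ketone carbonyl (C7a) and the alkyne by oxidative cyclisation to an oxanickelacyclopentene, which makes C7a–C3a and leaves nickel on the silyl-bearing carbon C4; β-carbon elimination then cleaves C7a–C5, re-forming the ketone and expanding the metallacycle to seven members, and C(sp2)–C(sp3) reductive elimination makes C4–C5. The closest known reaction type is the nickel-catalysed intermolecular insertion of internal alkynes into cyclobutanones to give cyclohexenones. Ring A is therefore closed as a six-membered carbocycle by two-carbon ring expansion, its last bond coming from reductive elimination at nickel and not from an addition to a π bond. No stereocentre is formed: C6 and C7 are not part of any bond that is made or broken, so the cis fusion and the absolute configuration of 9 pass unchanged into 14. The step needs (a) cleavage of C7a–C5 and not C7a–C7, secured by the easier migration of the primary carbon to nickel, (b) one orientation of the alkyne, secured by the preference of silicon for the carbon bound to nickel, which here has to outweigh the steric cost of bonding the ketal-bearing carbon to C7a, and (c) indifference of the catalyst to the C6'=C7' alkene, which as an unactivated 1,2-disubstituted alkene does not compete with the alkyne for oxidative cyclisation.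

**Step 9**
Reactants: 14 (4aR,8aS)-2-(2-butyl-1,3-dioxolan-2-yl)-3-(trimethylsilyl)-4a,7,8,8a-tetrahydronaphthalen-1(4H)-one
Product: 15 (4aR,8aS)-2-(2-butyl-1,3-dioxolan-2-yl)-4a,7,8,8a-tetrahydronaphthalen-1(4H)-one
Conditions: Bu4NF·3H2O, THF, 0 → 20 °C
Reagents that add atoms: none
Why: Fluoride adds to silicon and the alkenyl–silicon bond is cleaved with ipso protonation by the water of hydration (protodesilylation of an alkenylsilane), made easier here because the carbon that leaves silicon is β to the ketone; kept cold so that C7–H, which is α′ to the ketone, is not exchanged.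

**Step 10**
Reactants: 15 (4aR,8aS)-2-(2-butyl-1,3-dioxolan-2-yl)-4a,7,8,8a-tetrahydronaphthalen-1(4H)-one
Product: 17 (4aR,8aS)-2-(2-butyl-1,3-dioxolan-2-yl)-3,4,4a,7,8,8a-hexahydronaphthalen-1-yl trifluoromethanesulfonate, via lithium enolate 16 (not isolated)
Conditions: LiBH(s-Bu)3, THF, −78 °C; then N-(5-chloro-2-pyridyl)triflimide, −78 → 0 °C
Reagents that add atoms: N-(5-chloropyridin-2-yl)bis(trifluoromethanesulfonyl)imide, FC(F)(F)S(=O)(=O)N(c1ccc(Cl)cn1)S(=O)(=O)C(F)(F)F
Why: 1,4-Addition of hydride to the β-unsubstituted enone gives the lithium enolate regiospecifically across C7a–C3a and O-sulfonylation with the pyridyl triflimide fixes it as the tetrasubstituted enol triflate (conjugate reduction with enolate trapping), C7 never being deprotonated.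

**Step 11**
Reactants: 17 (4aR,8aS)-2-(2-butyl-1,3-dioxolan-2-yl)-3,4,4a,7,8,8a-hexahydronaphthalen-1-yl trifluoromethanesulfonate
Product: 18 methyl (4aR,8aS)-2-(2-butyl-1,3-dioxolan-2-yl)-3,4,4a,7,8,8a-hexahydronaphthalene-1-carboxylate (C1 on C7a)
Conditions: Pd(OAc)2 (cat.), dppp, CO (1 atm), MeOH, Et3N, DMF, 60 °C
Reagents that add atoms: carbon monoxide, [C-]#[O+]; methanol, CO
Why: Palladium-catalysed methoxycarbonylation of the enol triflate (oxidative addition to zerovalent palladium, CO insertion, methanolysis of the acyl complex) attaches C1 to C7a.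

**Step 12**
Reactants: 18 methyl (4aR,8aS)-2-(2-butyl-1,3-dioxolan-2-yl)-3,4,4a,7,8,8a-hexahydronaphthalene-1-carboxylate
Product: 20 enone with C5' ketone and C6'=C7' alkene (7-oxo derivative of 18), via allylic alcohol 19 (not isolated)
Conditions: SeO2 (cat.), t-BuOOH, CH2Cl2, 20 °C; then (n-Pr4N)RuO4 (cat.), NMO, 4 Å MS, CH2Cl2
Reagents that add atoms: selenium dioxide, O=[Se]=O; tert-butyl hydroperoxide, CC(C)(C)OO
Why: Selenium dioxide allylic oxidation (ene reaction then [2,3]-sigmatropic shift, which returns the double bond to C6'=C7') hydroxylates the allylic methylene C5' in preference to the allylic methine C6 and leaves the electron-poor ring A alkene alone, and perruthenate oxidation of the epimeric alcohols converges on one enone.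

**Step 13**
Reactants: 20 enone with C5' ketone and C6'=C7' alkene
Product: 21 C6',C7'-epoxy ketone
Conditions: 30 % H2O2, NaOH (cat.), MeOH, 0 °C
Reagents that add atoms: hydrogen peroxide, OO
Why: Nucleophilic (Weitz–Scheffer) epoxidation of the enone, with hydroperoxide adding to C7' from the face away from the neighbouring ring A methylene; the epoxide configuration is of no consequence because both carbons become trigonal again in the next step.

**Step 14**
Reactants: 21 C6',C7'-epoxy ketone
Product: 22 2-(phenylthio)enone (C5' ketone; SPh on C6'; C6'=C7')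
Conditions: PhSH, Et3N, EtOH, 20 → 50 °C
Reagents that add atoms: thiophenol, Sc1ccccc1
Why: Thiolate opens the epoxy ketone at the carbonyl-activated α-carbon C6' and the resulting β-hydroxy ketone loses water by E1cB, the established route from α,β-epoxy ketones to 2-(arylthio)enones.

**Step 15**
Reactants: 22 2-(phenylthio)enone
Product: 24 dienyl triflate (C4'=C5'(OTf)–C6'(SPh)=C7'), via lithium dienolate 23 (not isolated)
Conditions: LiN(i-Pr)2, THF, −78 °C; then N-(5-chloro-2-pyridyl)triflimide, −78 → 0 °C
Reagents that add atoms: N-(5-chloropyridin-2-yl)bis(trifluoromethanesulfonyl)imide, FC(F)(F)S(=O)(=O)N(c1ccc(Cl)cn1)S(=O)(=O)C(F)(F)F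
Why: Kinetic deprotonation by the amide base takes the α′ methylene proton at C4' rather than the γ methine proton at C6, and O-triflation of the cross-conjugated dienolate fixes the new C4'=C5' double bond (enol triflate formation).

**Step 16**
Reactants: 24 dienyl triflate
Product: 25 2-(phenylthio)diene (C4'=C5'–C6'(SPh)=C7'; ring A ester and ketal kept)
Conditions: Pd(OAc)2 (cat.), PPh3, HCO2H, n-Bu3N, DMF, 60 °C
Reagents that add atoms: none
Why: Palladium-catalysed formate reduction of the enol triflate (oxidative addition, formate exchange, loss of CO2, C–H reductive elimination) replaces the C5' oxygen by hydrogen and leaves the 2-(phenylthio)-1,3-diene.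

**Step 17**
Reactants: 26 methyl propiolate; 27 pentanal
Product: 29 methyl 4-hydroxyoct-2-ynoate (racemic), via lithium acetylide 28 (not isolated)
Conditions: LiN(SiMe3)2, THF, −78 °C; then pentanal; AcOH quench at −78 °C
Reagents that add atoms: none
Why: 1,2-Addition of the lithium acetylide of methyl propiolate to the aldehyde at −78 °C, where the acetylide does not add to its own ester, gives the racemic propargylic alcohol, whose stereocentre is removed in the next step.

**Step 18**
Reactants: 29 methyl 4-hydroxyoct-2-ynoate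
Product: 30 methyl 4-oxooct-2-ynoate
Conditions: IBX, EtOAc, 75 °C
Reagents that add atoms: none
Why: Oxidation of the propargylic alcohol with the hypervalent iodine reagent under neutral conditions gives the base-sensitive acetylenic keto ester.

**Step 19**
Reactants: 25 2-(phenylthio)diene; 30 methyl 4-oxooct-2-ynoate
Product: 31 bicyclo[2.2.2]octadiene adduct (C7a' ester; C3a' pentanoyl; SPh on C6'; H6 and H7 facing the C3a'=C7a' bridge)
Conditions: toluene, BHT (trace), 70 °C
Reagents that add atoms: none
Why: Diels–Alder reaction: the sulfur-substituted diene has its largest HOMO coefficient at C7' and the alkyne its largest LUMO coefficient at the carbon β to the ketone, so C7' joins the ester-bearing carbon (C7a') and C4' the acyl-bearing carbon (C3a'), the 'para' orientation of 2-thio dienes, and the dienophile adds to the diene face opposite the ring A carbons on C6 and C7, which sets C4' and C7' with H6 and H7 facing the new C3a'=C7a' bridge.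

**Step 20**
Reactants: 31 bicyclo[2.2.2]octadiene adduct
Product: 32 C6' ketone (bicyclo[2.2.2]octenone; esters and ketal kept)
Conditions: HgCl2, CaCO3, MeCN/H2O (4:1), 50 °C
Reagents that add atoms: water, O
Why: Mercury-assisted hydrolysis of the enol thioether (C-protonation to the thionium ion, capture by water, thiolate taken up by mercury) unmasks the C6' ketone, with carbonate buffering to keep the dioxolane.

**Step 21**
Reactants: 32 C6' ketone
Product: 33 6'-epi alcohol (hydroxyl on the side of ring A)
Conditions: NaBH4, MeOH/CH2Cl2 (1:1), −78 °C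
Reagents that add atoms: none
Why: Borohydride at −78 °C reduces the unhindered saturated bicyclic ketone much faster than the conjugated, fully substituted C3' ketone or the esters, and hydride enters C6' from the open face on the side of the C3a'=C7a' bridge because ring A (C5 and C7a) covers the other face, so the hydroxyl points toward ring A (6'-epi series).

**Step 22**
Reactants: 33 6'-epi alcohol
Product: 34 6'-(4-nitrobenzoate) with the C6' configuration of the target
Conditions: 4-O2NC6H4CO2H, PPh3, DIAD, THF, 0 → 20 °C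
Reagents that add atoms: 4-nitrobenzoic acid, OC(=O)c1ccc(cc1)[N+](=O)[O-]
Why: Mitsunobu reaction in its 4-nitrobenzoic acid form for hindered alcohols: the carboxylate displaces the oxyphosphonium group by SN2 from the unhindered side of the C3a'=C7a' bridge and inverts C6' to the configuration of the target.

**Step 23**
Reactants: 34 6'-(4-nitrobenzoate)
Product: 36 hydroxy diketo diacid (C1 and C1' acids; C3 and C3' ketones; free 6'-OH), via dilithium dicarboxylate 35 (not isolated)
Conditions: LiOH, THF/MeOH/H2O, 45 °C; then 2 M HCl to pH 1, THF, 20 °C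
Reagents that add atoms: lithium hydroxide, [Li+].[OH-]; water, O
Why: Hydroxide cleaves both methyl esters and the nitrobenzoate by acyl–oxygen fission and acidification then hydrolyses the dioxolane, no stereocentre of the molecule being enolisable under either condition.

**Step 24**
Reactants: 36 hydroxy diketo diacid
Product: 37 target dimer CNP0289078.1
Conditions: TsOH·H2O (cat.), toluene, 4 Å MS, 80 °C
Reagents that add atoms: none
Why: Acid-catalysed double enol-lactonisation: each (Z)-γ-keto acid closes 5-exo-trig to its hydroxy butenolide and loses water through the acyloxocarbenium ion to the thermodynamically preferred (Z)-butylidene lactone, while the secondary 6'-hydroxyl cannot reach C1' without prohibitive strain and stays free.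

**Compound list**

1 | 1,3-cyclohexadiene | C1=CC=CCC1 | starting material
2 | trichloroacetyl chloride | ClC(Cl)(Cl)C(=O)Cl | starting material
3 | dichloroketene | ClC(Cl)=C=O | intermediate
4 | rac-(1R,6S)-8,8-dichlorobicyclo[4.2.0]oct-2-en-7-one (cis-fused) | O=C2C(Cl)(Cl)[C@@H]1C=CCC[C@H]21 | intermediate
5 | rac-(1R,6S)-bicyclo[4.2.0]oct-2-en-7-one | O=C2C[C@@H]1C=CCC[C@H]21 | intermediate
6 | lithium rac-(1R,6S,7R)-bicyclo[4.2.0]oct-2-en-7-olate (endo) | [Li+].[O-][C@@H]2C[C@@H]1C=CCC[C@H]21 | intermediate
7 | rac-(1R,6S,7R)-bicyclo[4.2.0]oct-2-en-7-yl acetate (endo) | CC(=O)O[C@@H]2C[C@@H]1C=CCC[C@H]21 | intermediate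
8 | (1R,6S,7R)-bicyclo[4.2.0]oct-2-en-7-ol | O[C@@H]2C[C@@H]1C=CCC[C@H]21 | intermediate
9 | (1R,6S)-bicyclo[4.2.0]oct-2-en-7-one | O=C2C[C@@H]1C=CCC[C@H]21 | intermediate
10 | pentanoyl chloride | CCCCC(=O)Cl | starting material
11 | trimethylsilylacetylene | C#C[Si](C)(C)C | starting material
12 | 1-(trimethylsilyl)hept-1-yn-3-one | CCCCC(=O)C#C[Si](C)(C)C | intermediate
13 | 2-butyl-2-[(trimethylsilyl)ethynyl]-1,3-dioxolane | CCCCC1(C#C[Si](C)(C)C)OCCO1 | intermediate
14 | (4aR,8aS)-2-(2-butyl-1,3-dioxolan-2-yl)-3-(trimethylsilyl)-4a,7,8,8a-tetrahydronaphthalen-1(4H)-one | O=C2C(C3(CCCC)OCCO3)=C([Si](C)(C)C)C[C@@H]1C=CCC[C@H]21 | intermediate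
15 | (4aR,8aS)-2-(2-butyl-1,3-dioxolan-2-yl)-4a,7,8,8a-tetrahydronaphthalen-1(4H)-one | O=C2C(C3(CCCC)OCCO3)=CC[C@@H]1C=CCC[C@H]21 | intermediate
16 | lithium (4aR,8aS)-2-(2-butyl-1,3-dioxolan-2-yl)-3,4,4a,7,8,8a-hexahydronaphthalen-1-olate | [Li+].[O-]C2=C(C3(CCCC)OCCO3)CC[C@@H]1C=CCC[C@H]21 | intermediate
17 | (4aR,8aS)-2-(2-butyl-1,3-dioxolan-2-yl)-3,4,4a,7,8,8a-hexahydronaphthalen-1-yl trifluoromethanesulfonate | O=S(=O)(OC2=C(C3(CCCC)OCCO3)CC[C@@H]1C=CCC[C@H]21)C(F)(F)F | intermediate
18 | methyl (4aR,8aS)-2-(2-butyl-1,3-dioxolan-2-yl)-3,4,4a,7,8,8a-hexahydronaphthalene-1-carboxylate | COC(=O)C2=C(C3(CCCC)OCCO3)CC[C@@H]1C=CCC[C@H]21 | intermediate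
19 | methyl 2-(2-butyl-1,3-dioxolan-2-yl)-7-hydroxy-3,4,4a,7,8,8a-hexahydronaphthalene-1-carboxylate (C5' epimers; ring fusion as in 18) | COC(=O)C2=C(C3(CCCC)OCCO3)CC[C@@H]1C=CC(O)C[C@H]21 | intermediate
20 | methyl 2-(2-butyl-1,3-dioxolan-2-yl)-7-oxo-3,4,4a,7,8,8a-hexahydronaphthalene-1-carboxylate (ring fusion as in 18) | COC(=O)C2=C(C3(CCCC)OCCO3)CC[C@@H]1C=CC(=O)C[C@H]21 | intermediate
21 | methyl 2-(2-butyl-1,3-dioxolan-2-yl)-5,6-epoxy-7-oxo-3,4,4a,5,6,7,8,8a-octahydronaphthalene-1-carboxylate (epoxide on the face opposite the ring A methylene at the fusion) | COC(=O)C2=C(C3(CCCC)OCCO3)CC[C@@H]1[C@H]4O[C@H]4C(=O)C[C@H]21 | intermediate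
22 | methyl 2-(2-butyl-1,3-dioxolan-2-yl)-7-oxo-6-(phenylthio)-3,4,4a,7,8,8a-hexahydronaphthalene-1-carboxylate | COC(=O)C2=C(C3(CCCC)OCCO3)CC[C@@H]1C=C(Sc4ccccc4)C(=O)C[C@H]21 | intermediate
23 | lithium dienolate of 22 (O on C5'; C4'=C5') | COC(=O)C2=C(C3(CCCC)OCCO3)CC[C@@H]1C=C(Sc4ccccc4)C([O-])=C[C@H]21.[Li+] | intermediate
24 | methyl 2-(2-butyl-1,3-dioxolan-2-yl)-6-(phenylthio)-7-(trifluoromethylsulfonyloxy)-3,4,4a,8a-tetrahydronaphthalene-1-carboxylate | COC(=O)C2=C(C3(CCCC)OCCO3)CC[C@@H]1C=C(Sc4ccccc4)C(OS(=O)(=O)C(F)(F)F)=C[C@H]21 | intermediate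
25 | methyl 2-(2-butyl-1,3-dioxolan-2-yl)-6-(phenylthio)-3,4,4a,8a-tetrahydronaphthalene-1-carboxylate (cis-fused diene) | COC(=O)C2=C(C3(CCCC)OCCO3)CC[C@@H]1C=C(Sc4ccccc4)C=C[C@H]21 | intermediate
26 | methyl propiolate | C#CC(=O)OC | starting material
27 | pentanal | CCCCC=O | starting material
28 | lithium acetylide of methyl propiolate | [Li+].[C-]#CC(=O)OC | intermediate
29 | methyl 4-hydroxyoct-2-ynoate (racemic) | CCCCC(O)C#CC(=O)OC | intermediate
30 | methyl 4-oxooct-2-ynoate | CCCCC(=O)C#CC(=O)OC | intermediate
31 | dimethyl 6-(2-butyl-1,3-dioxolan-2-yl)-3-pentanoyl-9-(phenylthio)-1,4,4a,7,8,8a-hexahydro-1,4-ethenonaphthalene-2,5-dicarboxylate (H-4a and H-8a cis, facing the C2=C3 bridge) | COC(=O)C2=C(C5(CCCC)OCCO5)CC[C@@H]1[C@H]3C(C(=O)OC)=C(C(=O)CCCC)[C@H](C=C3Sc4ccccc4)[C@H]21 | intermediate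
32 | dimethyl 6-(2-butyl-1,3-dioxolan-2-yl)-9-oxo-3-pentanoyl-1,4,4a,7,8,8a-hexahydro-1,4-ethanonaphthalene-2,5-dicarboxylate | COC(=O)C2=C(C5(CCCC)OCCO5)CC[C@@H]1[C@H]3C(C(=O)OC)=C(C(=O)CCCC)[C@H](CC3=O)[C@H]21 | intermediate
33 | 9-hydroxy analogue of 32 with the hydroxyl on the side of ring A (6'-epi) | COC(=O)C2=C(C5(CCCC)OCCO5)CC[C@@H]1[C@H]3C(C(=O)OC)=C(C(=O)CCCC)[C@H](C[C@H]3O)[C@H]21 | intermediate
34 | 9-(4-nitrobenzoyloxy) analogue of 32 with the ester on the side of the C2=C3 bridge (C6' as in the target) | COC(=O)C2=C(C5(CCCC)OCCO5)CC[C@@H]1[C@H]3C(C(=O)OC)=C(C(=O)CCCC)[C@H](C[C@@H]3OC(=O)c4ccc(cc4)[N+](=O)[O-])[C@H]21 | intermediate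
35 | dilithium 6-(2-butyl-1,3-dioxolan-2-yl)-9-hydroxy-3-pentanoyl-1,4,4a,7,8,8a-hexahydro-1,4-ethanonaphthalene-2,5-dicarboxylate | [Li+].[Li+].[O-]C(=O)C2=C(C5(CCCC)OCCO5)CC[C@@H]1[C@H]3C(C([O-])=O)=C(C(=O)CCCC)[C@H](C[C@@H]3O)[C@H]21 | intermediate
36 | 9-hydroxy-3,6-dipentanoyl-1,4,4a,7,8,8a-hexahydro-1,4-ethanonaphthalene-2,5-dicarboxylic acid (in equilibrium with its lactol forms) | OC(=O)C2=C(C(=O)CCCC)CC[C@@H]1[C@H]3C(C(O)=O)=C(C(=O)CCCC)[C@H](C[C@@H]3O)[C@H]21 | intermediate
37 | CNP0289078.1: (Z,Z)-bis(butylidene) dilactone joined C6–C7' and C7–C4', 6'-hydroxyl on the side of the C3a'=C7a' bridge | CCC/C=C1\OC(=O)C2=C1CC[C@@H]1[C@H]3C4=C(/C(=C/CCC)OC4=O)[C@H](C[C@@H]3O)[C@H]21 | target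

**Step count**

Total: 24 steps. Longest linear sequence: 20 steps (steps 1–5, 8–16, 19–24).

**Steps most likely to fail**

Step 8. The oxidative cyclisation has to bond the quaternary, ketal-bearing alkyne carbon to the ketone carbon, and this may be too slow, so that zerovalent nickel is consumed by alkyne oligomerisation or by unproductive opening of the cyclobutanone. The fallback carries C3 at the alcohol level, which makes the alkyne smaller and gives an oxygen that later takes silicon off C4. It sets out from 12 and 9 and comes back at 17. Reduction of 12 (NaBH4, CeCl3·7H2O, MeOH) gives 1-(trimethylsilyl)hept-1-yn-3-ol F1. Silylation (Et3SiCl, imidazole) gives the triethylsilyl ether F2. Insertion into 9 under the conditions of step 8 gives the enone F3 as two C3 epimers that converge later. Bu4NF removes the O-silyl group, and the alkoxide, which is cis to the trimethylsilyl group across C3a=C4, takes silicon from carbon by a 1,4 carbon-to-oxygen shift, a well-known easy protodesilylation, to give the hydroxy enone F4. LiBH(s-Bu)3 (two equivalents, the first spent on the hydroxyl) followed by the pyridyl triflimide gives the hydroxy enol triflate F5. IBX gives the keto enol triflate F6, and ketalisation as in step 7 gives 17.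

Step 22. The hydroxyl of 33 sits in the pocket under ring A, so formation of the bulky oxyphosphonium ion may be slow and elimination toward C5' or acylation with retention may take over. The fallback activates the oxygen with a small sulfonyl group and uses an oxygen nucleophile that needs no ester cleavage. It sets out from 33 and comes back at 36. Tf2O and pyridine (CH2Cl2, −30 °C) give the 6'-triflate F7. n-Bu4NNO2 (MeCN, 20 °C) displaces it with inversion to the nitrite ester F8, which is hydrolysed on aqueous work-up to the 6'-alcohol of target configuration F9. F9 is taken through step 23 in place of 34 and gives 36.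

Step 9. Cleavage of the alkenyl–silicon bond may be slow, and the basic fluoride may meanwhile epimerise C7 or move the enone double bond. The fallback reduces first and removes silicon last, when the carbanion that leaves silicon is a vinylogous ester enolate. It sets out from 14 and comes back at 18. Reductive triflation of 14 (Li, NH3/THF, t-BuOH, −78 °C; then the pyridyl triflimide after removal of ammonia) gives the 4-silyl enol triflate F10. Methoxycarbonylation as in step 11 gives the allylsilane ester F11. Bu4NF in wet THF cleaves C4–Si, and protonation (with DBU equilibration if some β,γ-isomer forms) gives 18.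

**Further compounds**

F1 | step 8 | 1-(trimethylsilyl)hept-1-yn-3-ol (racemic) | CCCCC(O)C#C[Si](C)(C)C
F2 | step 8 | triethyl{[1-(trimethylsilyl)hept-1-yn-3-yl]oxy}silane | CCCCC(O[Si](CC)(CC)CC)C#C[Si](C)(C)C
F3 | step 8 | (4aR,8aS)-2-[1-(triethylsilyloxy)pentyl]-3-(trimethylsilyl)-4a,7,8,8a-tetrahydronaphthalen-1(4H)-one (C3 epimers) | O=C2C(C(CCCC)O[Si](CC)(CC)CC)=C([Si](C)(C)C)C[C@@H]1C=CCC[C@H]21
F4 | step 8 | (4aR,8aS)-2-(1-hydroxypentyl)-4a,7,8,8a-tetrahydronaphthalen-1(4H)-one (C3 epimers) | O=C2C(C(O)CCCC)=CC[C@@H]1C=CCC[C@H]21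
F5 | step 8 | (4aR,8aS)-2-(1-hydroxypentyl)-3,4,4a,7,8,8a-hexahydronaphthalen-1-yl trifluoromethanesulfonate (C3 epimers) | O=S(=O)(OC2=C(C(O)CCCC)CC[C@@H]1C=CCC[C@H]21)C(F)(F)F
F6 | step 8 | (4aR,8aS)-2-pentanoyl-3,4,4a,7,8,8a-hexahydronaphthalen-1-yl trifluoromethanesulfonate | O=S(=O)(OC2=C(C(=O)CCCC)CC[C@@H]1C=CCC[C@H]21)C(F)(F)F
F7 | step 22 | 6'-triflate of 33 (9-trifluoromethylsulfonyloxy analogue of 32, sulfonate on the side of ring A) | COC(=O)C2=C(C5(CCCC)OCCO5)CC[C@@H]1[C@H]3C(C(=O)OC)=C(C(=O)CCCC)[C@H](C[C@H]3OS(=O)(=O)C(F)(F)F)[C@H]21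
F8 | step 22 | 6'-nitrite ester with inverted C6' | COC(=O)C2=C(C5(CCCC)OCCO5)CC[C@@H]1[C@H]3C(C(=O)OC)=C(C(=O)CCCC)[C@H](C[C@@H]3ON=O)[C@H]21
F9 | step 22 | 9-hydroxy analogue of 32 with the hydroxyl on the side of the C2=C3 bridge (C6' as in the target) | COC(=O)C2=C(C5(CCCC)OCCO5)CC[C@@H]1[C@H]3C(C(=O)OC)=C(C(=O)CCCC)[C@H](C[C@@H]3O)[C@H]21
F10 | step 9 | (4aR,8aS)-2-(2-butyl-1,3-dioxolan-2-yl)-3-(trimethylsilyl)-3,4,4a,7,8,8a-hexahydronaphthalen-1-yl trifluoromethanesulfonate (C4 epimers) | O=S(=O)(OC2=C(C3(CCCC)OCCO3)C([Si](C)(C)C)C[C@@H]1C=CCC[C@H]21)C(F)(F)F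
F11 | step 9 | methyl (4aR,8aS)-2-(2-butyl-1,3-dioxolan-2-yl)-3-(trimethylsilyl)-3,4,4a,7,8,8a-hexahydronaphthalene-1-carboxylate (C4 epimers) | COC(=O)C2=C(C3(CCCC)OCCO3)C([Si](C)(C)C)C[C@@H]1C=CCC[C@H]21
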